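**Retrosynthetic overview**

1. Feature the strategy rests on: in the depsidone core (ring A = C1–C4a/C11a, ether O5, ring B = C5a–C9a, ester O10, carbonyl C11), O10 sits on C9a, next to the ether-bearing C5a, and C5a is para to C8, whose oxygen becomes the pyranone oxygen. Ring B can therefore enter as a 4-hydroxy-2-methylphenyl ether that lacks O10.
2. Last disconnections: the A-ring methyl ether (BCl3), then the pyranone ring at C7/C8 (acylation/oxa-Michael with 3,3-dimethylacrylic acid). This ring is formed last.
3. Key disconnection: the C9a–O10 bond of the seven-membered lactone, traced back to a 2-aryloxybenzoic acid with a free para-phenol through a transient six-membered spiro ketal lactone.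
4. The diaryl ether C4a–O5 comes from SNAr of a mono-protected methylhydroquinone on a 2-fluoro-3-formylbenzoate; the protecting groups are 4-methoxybenzyl (PMB) so that one acid step frees both acid and phenol.
5. Ring A comes from 3,5-difluorotoluene (formylation, methoxide SNAr, iodination, carbonylation). Ring order: A and B are bought aromatic, then the lactone ring, then the pyranone.

Key step: step 9

Remark: the target has no stereocentre, so no enantiocontrol is needed; the spiro carbon of 13 is formed as a racemate and is lost in the same flask.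
Remark: locants on the tricycle follow 11H-dibenzo[b,e][1,4]dioxepin-11-one as given in line 1.

Step 1
Reactants: 1 3,5-difluorotoluene
Product: 3 2,6-difluoro-4-methylbenzaldehyde, via aryllithium 2 (not isolated)
Conditions: n-BuLi, THF, −78 °C; DMF, −78 °C → 0 °C; aq. HCl
Reagents that add atoms: N,N-dimethylformamide, CN(C)C=O
Why: The ring hydrogen between the two fluorines is the most acidic, so directed ortho-lithiation should occur there and DMF formylates the aryllithium (ortho-lithiation/formylation).

Step 2
Reactants: 3 2,6-difluoro-4-methylbenzaldehyde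
Product: 4 2-fluoro-6-methoxy-4-methylbenzaldehyde
Conditions: NaOMe (1.05 equiv), MeOH, 0 °C → rt
Reagents that add atoms: sodium methoxide, [Na+].[O-]C
Why: SNAr at a fluoride ortho to the formyl group; the two fluorides are equivalent and the first methoxy group deactivates the ring, so mono-substitution should be clean.

Step 3
Reactants: 4 2-fluoro-6-methoxy-4-methylbenzaldehyde
Product: 5 2-fluoro-3-iodo-6-methoxy-4-methylbenzaldehyde
Conditions: NIS, TFA, MeCN, rt, dark
Reagents that add atoms: N-iodosuccinimide, O=C1CCC(=O)N1I
Why: Electrophilic aromatic iodination should go para to the methoxy group (C3, flanked by F and CH3) and not to the more crowded site ortho to it.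

Step 4
Reactants: 5 2-fluoro-3-iodo-6-methoxy-4-methylbenzaldehyde
Product: 6 4-methoxybenzyl 2-fluoro-3-formyl-4-methoxy-6-methylbenzoate
Conditions: Pd(OAc)2 (cat.), Xantphos (cat.), CO (1 atm), 4-methoxybenzyl alcohol, Et3N, toluene, 80 °C
Reagents that add atoms: carbon monoxide, [C-]#[O+]; 4-methoxybenzyl alcohol, COc1ccc(CO)cc1
Why: Palladium-catalysed alkoxycarbonylation of the aryl iodide; the amine base does not generate alkoxide, so the activated fluoride should be kept.

Step 5
Reactants: 7 4-hydroxy-2-methylbenzaldehyde
Product: 8 4-[(4-methoxybenzyl)oxy]-2-methylbenzaldehyde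
Conditions: PMBCl, K2CO3, DMF, 60 °C
Reagents that add atoms: 4-methoxybenzyl chloride, COc1ccc(CCl)cc1
Why: Williamson etherification of the phenol; starting from the aldehyde fixes which hydroquinone oxygen is protected.

Step 6
Reactants: 8 4-[(4-methoxybenzyl)oxy]-2-methylbenzaldehyde
Product: 10 4-[(4-methoxybenzyl)oxy]-2-methylphenol, via aryl formate 9 (not isolated)
Conditions: mCPBA, NaHCO3, CH2Cl2, 0 °C → rt; then K2CO3 (cat.), MeOH, rt
Reagents that add atoms: 3-chloroperoxybenzoic acid, OOC(=O)c1cccc(Cl)c1
Why: Baeyer–Villiger (Dakin-type) oxidation in which the electron-rich aryl group migrates, followed by methanolysis of the formate, gives the phenol whose free hydroxyl is the one next to the methyl group.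

Step 7
Reactants: 6 4-methoxybenzyl 2-fluoro-3-formyl-4-methoxy-6-methylbenzoate; 10 4-[(4-methoxybenzyl)oxy]-2-methylphenol
Product: 11 4-methoxybenzyl 3-formyl-4-methoxy-2-{4-[(4-methoxybenzyl)oxy]-2-methylphenoxy}-6-methylbenzoate
Conditions: K2CO3, DMF, 60 °C
Reagents that add atoms: none
Why: SNAr by the phenoxide on a fluoride flanked by a formyl and an ester group (doubly activated), which should tolerate the single ortho methyl group of the nucleophile.

Step 8
Reactants: 11 4-methoxybenzyl 3-formyl-4-methoxy-2-{4-[(4-methoxybenzyl)oxy]-2-methylphenoxy}-6-methylbenzoate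
Product: 12 3-formyl-2-(4-hydroxy-2-methylphenoxy)-4-methoxy-6-methylbenzoic acid
Conditions: TFA, pentamethylbenzene, CH2Cl2, 0 °C → rt
Reagents that add atoms: none
Why: Acidolysis cleaves the PMB ester and the PMB ether together while pentamethylbenzene traps the 4-methoxybenzyl cation; the methyl ether, aldehyde and diaryl ether are stable to TFA, and no basic hydrolysis of the hindered ester is needed.

Step 9
Reactants: 12 3-formyl-2-(4-hydroxy-2-methylphenoxy)-4-methoxy-6-methylbenzoic acid
Product: 14 8-hydroxy-3-methoxy-1,6-dimethyl-11-oxo-11H-dibenzo[b,e][1,4]dioxepine-4-carbaldehyde, via spiro ketal lactone 13 (not isolated)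
Conditions: PhI(OAc)2 (1.05 equiv), 4 Å MS, HFIP, 0 °C; then TFA, CH2Cl2, 0 °C → rt
Reagents that add atoms: none
Why: Proposed new method: ligand exchange of the C8 phenol of 12 at iodine(III) and loss of iodobenzene should give a 4-aryloxyphenoxenium equivalent whose para carbon C5a, although it already carries O5, is trapped by the A-ring carboxylate to give the spiro ketal lactone 13; protonation of the dienone carbonyl then makes C9a electrophilic, the lactone carbonyl oxygen bridges to C9a through a dioxolanylium ion, the old C5a–O bond opens to an oxocarbenium ion held by O5, and loss of the C9a proton rearomatises ring B. The closest known reaction types are iodine(III) spirolactonisation of para-substituted phenols that carry a carboxylic acid, iodine(III) formation of quinone monoketals from para-alkoxyphenols, and the acid-induced dienone–phenol rearrangement of spirolactone dienones with acyloxy migration; their combination at an aryloxy-bearing (ketal) carbon with growth of the spiro ring into a seven-membered lactone is the part treated here as not yet shown. The six-membered ring closes by ipso attack of the carboxylate at C5a (6-exo-trig with respect to ring B), the bridge forms by 5-exo-trig attack at C9a, and the seven-membered lactone arises from the six-membered one by this 1,2-acyloxy shift (six-to-seven ring expansion). No stereocentre remains, since the spiro carbon of 13 is racemic and becomes sp2 again. The step needs the shift to go to C9a and not to the methyl-bearing C6, which should hold because bridging to C6 is reversible and only the C9a adduct can lose a proton to aromatise; the oxidation is chemoselective because ring B carries the only free phenol, the A-ring oxygen being a methyl ether and the formyl group inert to iodine(III). Water has to be excluded, since hydrolysis of the ketal acylal would release methylbenzoquinone.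

Step 10
Reactants: 14 8-hydroxy-3-methoxy-1,6-dimethyl-11-oxo-11H-dibenzo[b,e][1,4]dioxepine-4-carbaldehyde; 15 3,3-dimethylacrylic acid
Product: 17 mollicellin A 3-O-methyl ether, via enone 16 (not isolated)
Conditions: Eaton's reagent (P2O5 in MeSO3H), 60 °C
Reagents that add atoms: none
Why: Friedel–Crafts acylation ortho to the C8 phenol followed by oxa-Michael closure builds the 2,2-dimethylpyranone; C7 (between OH and CH3, para to O10) should be preferred over C9 (between two oxygens), as orcinol-type phenols are acylated between hydroxyl and methyl, while ring A is deactivated by its formyl and acyl groups and both positions ortho to O5 on ring B are blocked against xanthone formation.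

Step 11
Reactants: 17 mollicellin A 3-O-methyl ether
Product: 18 mollicellin A
Conditions: BCl3, CH2Cl2, −78 °C → 0 °C; aq. NaHCO3
Reagents that add atoms: none
Why: Chelation-assisted demethylation: boron bound between the formyl oxygen and the ortho methoxy oxygen should allow chloride to remove only that methyl group, leaving the lactone and the pyranone ether intact at low temperature.

**Compound list**

1 | 3,5-difluorotoluene | Cc1cc(F)cc(F)c1 | starting material
2 | (2,6-difluoro-4-methylphenyl)lithium | [Li]c1c(F)cc(C)cc1F | intermediate (not isolated)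
3 | 2,6-difluoro-4-methylbenzaldehyde | Cc1cc(F)c(C=O)c(F)c1 | intermediate
4 | 2-fluoro-6-methoxy-4-methylbenzaldehyde | COc1cc(C)cc(F)c1C=O | intermediate
5 | 2-fluoro-3-iodo-6-methoxy-4-methylbenzaldehyde | COc1cc(C)c(I)c(F)c1C=O | intermediate
6 | 4-methoxybenzyl 2-fluoro-3-formyl-4-methoxy-6-methylbenzoate | COc1cc(C)c(C(=O)OCc2ccc(OC)cc2)c(F)c1C=O | intermediate
7 | 4-hydroxy-2-methylbenzaldehyde | Cc1cc(O)ccc1C=O | starting material
8 | 4-[(4-methoxybenzyl)oxy]-2-methylbenzaldehyde | Cc1cc(OCc2ccc(OC)cc2)ccc1C=O | intermediate
9 | 4-[(4-methoxybenzyl)oxy]-2-methylphenyl formate | Cc1cc(OCc2ccc(OC)cc2)ccc1OC=O | intermediate (not isolated)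
10 | 4-[(4-methoxybenzyl)oxy]-2-methylphenol | Cc1cc(OCc2ccc(OC)cc2)ccc1O | intermediate
11 | 4-methoxybenzyl 3-formyl-4-methoxy-2-{4-[(4-methoxybenzyl)oxy]-2-methylphenoxy}-6-methylbenzoate | COc1cc(C)c(C(=O)OCc2ccc(OC)cc2)c(Oc2ccc(OCc3ccc(OC)cc3)cc2C)c1C=O | intermediate
12 | 3-formyl-2-(4-hydroxy-2-methylphenoxy)-4-methoxy-6-methylbenzoic acid | Cc1cc(OC)c(C=O)c(Oc2ccc(O)cc2C)c1C(=O)O | intermediate
13 | 7-methoxy-2',5-dimethyl-4,4'-dioxo-4H-spiro[1,3-benzodioxine-2,1'-cyclohexa-2',5'-diene]-8-carbaldehyde (racemic spiro carbon) | Cc1cc(OC)c(C=O)c2c1C(=O)OC1(O2)C=CC(=O)C=C1C | intermediate (not isolated)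
14 | 8-hydroxy-3-methoxy-1,6-dimethyl-11-oxo-11H-dibenzo[b,e][1,4]dioxepine-4-carbaldehyde | Cc1cc(OC)c(C=O)c2c1C(=O)Oc1cc(O)cc(C)c1O2 | intermediate
15 | 3,3-dimethylacrylic acid (3-methylbut-2-enoic acid) | CC(C)=CC(=O)O | starting material
16 | 8-hydroxy-3-methoxy-1,6-dimethyl-7-(3-methylbut-2-enoyl)-11-oxo-11H-dibenzo[b,e][1,4]dioxepine-4-carbaldehyde | Cc1cc(OC)c(C=O)c2c1C(=O)Oc1cc(O)c(C(=O)C=C(C)C)c(C)c1O2 | intermediate (not isolated)
17 | mollicellin A 3-O-methyl ether | Cc1cc(OC)c(C=O)c2c1C(=O)Oc1cc3c(c(C)c1O2)C(=O)CC(C)(C)O3 | intermediate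
18 | mollicellin A | Cc1cc(O)c(C=O)c2c1C(=O)Oc1cc3c(c(C)c1O2)C(=O)CC(C)(C)O3 | target

**Step count and risks**

Total step count: 11. Longest linear sequence: 9 steps (steps 1–4, then 7–11); the B-ring branch (steps 5–6) joins at step 7.

Steps most likely to fail:

Step 9 (bears the label "Proposed new method:"). The ketal acylal carbon of 13 may ionise and be intercepted by adventitious water, acetate or trifluoroacetate, so that ring B is lost as a quinone before the acyloxy group shifts; the phenoxenium equivalent may also be trapped intermolecularly. The fallback uses known chemistry: O10 is brought in with ring B and the lactone is closed by dehydration. It sets out from 6 and comes back to the route at 14. Commercial 2,4-dihydroxy-6-methylbenzaldehyde is bis-alkylated with 4-methoxybenzyl chloride (K2CO3, DMF) to 2,4-bis[(4-methoxybenzyl)oxy]-6-methylbenzaldehyde F1. Baeyer–Villiger oxidation with mCPBA gives 2,4-bis[(4-methoxybenzyl)oxy]-6-methylphenyl formate F2, and methanolysis gives 2,4-bis[(4-methoxybenzyl)oxy]-6-methylphenol F3. SNAr of F3 on 6 (Cs2CO3, DMF) gives 4-methoxybenzyl 2-{2,4-bis[(4-methoxybenzyl)oxy]-6-methylphenoxy}-3-formyl-4-methoxy-6-methylbenzoate F4. TFA with pentamethylbenzene frees 2-(2,4-dihydroxy-6-methylphenoxy)-3-formyl-4-methoxy-6-methylbenzoic acid F5. Lactonisation with DCC at high dilution, where only the ortho hydroxyl can reach the acid, gives 14.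

Step 10. Acylation may go to C9 in place of C7, and the free formyl group may condense with the phenolic ring in the hot acid. The fallback separates the ring functionalisation from the acylation and avoids strong acid; it sets out from 14 and comes back at 16, which closes to 17 with Et3N. Iodination of 14 with NIS at room temperature gives 8-hydroxy-7-iodo-3-methoxy-1,6-dimethyl-11-oxo-11H-dibenzo[b,e][1,4]dioxepine-4-carbaldehyde F6, whose site can be checked and any C9 isomer removed before the C5 unit is committed. Carbonylative Stille coupling of F6 with tributyl(2-methylprop-1-enyl)stannane under CO (Pd(PPh3)4, dioxane, 80 °C) then gives 16.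

Step 11. The Lewis acid may open the 2,2-dimethylpyranone ether or the lactone in competition with demethylation. The fallback changes the order so that the pyranone never meets BCl3; it sets out from 14 and comes back at 18. BCl3 on 14 gives 3,8-dihydroxy-1,6-dimethyl-11-oxo-11H-dibenzo[b,e][1,4]dioxepine-4-carbaldehyde F7. Annulation of F7 with 15 in Eaton's reagent then passes through 3,8-dihydroxy-1,6-dimethyl-7-(3-methylbut-2-enoyl)-11-oxo-11H-dibenzo[b,e][1,4]dioxepine-4-carbaldehyde F8 and gives 18 directly. The A-ring hydroxyl is hydrogen-bonded to the formyl group on a ring with two acyl substituents, so ring B should remain the more nucleophilic.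

Further compounds
F1 | step 9 | 2,4-bis[(4-methoxybenzyl)oxy]-6-methylbenzaldehyde | Cc1cc(OCc2ccc(OC)cc2)cc(OCc2ccc(OC)cc2)c1C=O
F2 | step 9 | 2,4-bis[(4-methoxybenzyl)oxy]-6-methylphenyl formate | Cc1cc(OCc2ccc(OC)cc2)cc(OCc2ccc(OC)cc2)c1OC=O
F3 | step 9 | 2,4-bis[(4-methoxybenzyl)oxy]-6-methylphenol | Cc1cc(OCc2ccc(OC)cc2)cc(OCc2ccc(OC)cc2)c1O
F4 | step 9 | 4-methoxybenzyl 2-{2,4-bis[(4-methoxybenzyl)oxy]-6-methylphenoxy}-3-formyl-4-methoxy-6-methylbenzoate | Cc1cc(OC)c(C=O)c(Oc2c(C)cc(OCc3ccc(OC)cc3)cc2OCc2ccc(OC)cc2)c1C(=O)OCc1ccc(OC)cc1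
F5 | step 9 | 2-(2,4-dihydroxy-6-methylphenoxy)-3-formyl-4-methoxy-6-methylbenzoic acid | Cc1cc(OC)c(C=O)c(Oc2c(C)cc(O)cc2O)c1C(=O)O
F6 | step 10 | 8-hydroxy-7-iodo-3-methoxy-1,6-dimethyl-11-oxo-11H-dibenzo[b,e][1,4]dioxepine-4-carbaldehyde | Cc1cc(OC)c(C=O)c2c1C(=O)Oc1cc(O)c(I)c(C)c1O2
F7 | step 11 | 3,8-dihydroxy-1,6-dimethyl-11-oxo-11H-dibenzo[b,e][1,4]dioxepine-4-carbaldehyde | Cc1cc(O)c(C=O)c2c1C(=O)Oc1cc(O)cc(C)c1O2
F8 | step 11 | 3,8-dihydroxy-1,6-dimethyl-7-(3-methylbut-2-enoyl)-11-oxo-11H-dibenzo[b,e][1,4]dioxepine-4-carbaldehyde | Cc1cc(O)c(C=O)c2c1C(=O)Oc1cc(O)c(C(=O)C=C(C)C)c(C)c1O2
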